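The numbers in the tables were computed with made-up constants, and the scatter is random.

- I started from the catalyst.

- elm: substrate 0.10 M; gas phase 3.7 mM (held); free catalyst 0.20 mM; impurity 92 µM; the very flask that is asked about, followed so far
- flask: substrate 0.10 M; gas phase 3.7 mM (held); free catalyst 0.20 mM; impurity 92 µM; time 4.0 min

elm run (percent of the substrate charged)

| time / s | target / % | substrate / % |
|---|---|---|
| 10.0 | 3.8 | 94.4 |
| 15.0 | 7.5 | 95.5 |
| 25.0 | 9.7 | 90.7 |
| 30.0 | 10.0 | 89.1 |
| 40.0 | 13.7 | 87.7 |
| 50.0 | 15.0 | 83.0 |

(each reading ± 1 percentage point)

- the numbers in the tables scatter by 1 percentage point (one standard deviation)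
- at the start none of the gas phase is in solution

- autumn: doubling the amount of free catalyst, all else as stated
- noon: doubling the transfer coefficient of the gas phase, all else as stated
- summer: doubling the saturation concentration of gas phase, all else as stated

* target at 4.0 min, in percent of the substrate charged
* the change that raises the amount of target at 4.0 min, in percent of the substrate charged most ("none" if none brings more than 2 percentage points) (autumn / noon / summer / none)
* amount of target at 4.0 min, in percent of the substrate charged, after noon

- My bench rule was to treat the substrate as pseudo-first-order, losing a constant fraction per second. The last reading of the flask gave 0.00325 s⁻¹, and carried to 4.0 min that meant 54.2%.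
- That rule holds while the catalyst stays as charged, but here the ratio of impurity to catalyst was 0.460, which is not small. If the impurity took catalyst one for one, the end state of the catalyst was the surviving share, charged catalyst minus impurity over charged catalyst, 54.0%.
- Running at that share from the last reading onward gave 39.1%, so I committed to the middle, 46.6%, which is lower than the forecast.
- On the same one-for-one reckoning, doubling the catalyst left 0.308 mM against 0.108 mM, which is 2.85 times as much, so I chose autumn. Target already stood at 3.8% after 10.0 s, with no visible lag, so I expected little from noon.
- The forecast gave 60% (47% to 73%), autumn as the best change, and 62% (48% to 80%) after noon. It allowed for “the impurity taking up part of the catalyst”.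
- The flask gave 48.9%, 11 percentage points below the forecast. Autumn brought 34 points, summer 3.1 points and noon 0.16 points, which left 49.1% after noon.

    substrate + dissolved gas + free catalyst → free catalyst + target (k = 1.80 × 10⁵ M⁻² s⁻¹)
    dissolved gas + free catalyst ⇌ idle complex, settled at all times (K = 7200 M⁻¹)
    free catalyst + impurity → spent catalyst (k = 7700 M⁻¹ s⁻¹)
    gas phase ⇌ dissolved gas, rate k4*(csat - [dissolved gas]) (kL = 2.30 s⁻¹)

- In the flask, free catalyst had a half-life of 0.39 min against the impurity at 1.36 min, shorter than the 4.0 min asked. At 4.00 min spent catalyst stood at 46.0%, and free catalyst plus idle complex at 54.0%.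
- With 3.7 × 10⁻⁵ M of impurity in the neighbour flask, the one-for-one reckoning gave a surviving share of 81.5%. Scaling the logarithm of the substrate left in the flask by 1.51 gave 63.7% of target. The computed neighbour gave 61.6%, with spent catalyst at 18.5%.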